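The ratio of the rate constant of the step that makes target to that of the step that destroys it, 45.5, is the weight that turns what stands in a flask into a ceiling for free target, and this is the flask on which I am examined:

    starting material + free catalyst ⇌ catalyst intermediate A (K1 = 34 M⁻¹, k1 = 990 M⁻¹ s⁻¹)
    partner + catalyst intermediate A → free catalyst + target (k2 = 100 M⁻¹ s⁻¹)
    second substrate + free catalyst ⇌ catalyst intermediate B (K3 = 4.0 M⁻¹, k3 = 370 M⁻¹ s⁻¹)
    partner + catalyst intermediate B → free catalyst + second product (k4 = 75 M⁻¹ s⁻¹)
    starting material + target → side product (k5 = 2.2 M⁻¹ s⁻¹)
    free catalyst + target ⇌ idle complex, settled at all times (K6 = 3.8 M⁻¹)

all flasks: second substrate 0.200 M; partner 0.110 M; free catalyst 0.26 mM; time 40 s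

| run | starting material |
|---|---|
| noon | 0.012 M |
| midnight | 0.025 M |
| summer | 0.050 M |
| autumn | 0.10 M |
| winter | 0.20 M |

- [target] (only what is free in solution) at the end for noon, midnight, summer, autumn, winter, in this order
- how the row runs (rises all the way / hardly changes / rises, then falls / falls, then rises / falls all the way)

- a species is counted by the starting material in it: one side product counts as two
- amounts and yields of target count idle complex too
- the concentration of target that is asked is that of its free form alone
- "hardly changes" means that all values lie within two and a half points (for a concentration: within two and a half percent of the largest)
- run time (noon): 40 s

*What happens to target once it is made?* Partner and catalyst intermediate A make it at a rate proportional to [partner][catalyst intermediate A], while starting material destroys it at a rate proportional to [starting material][target], and since the loss is pseudo-first-order in [target], making and loss balance at a ceiling, a quasi-steady level that moves as the flask runs down, equal to the weight times [partner][catalyst intermediate A]/[starting material].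

*How do you get [catalyst intermediate A] from the charge?* Partner drains it while it forms and falls back, so I take its standing level, which is 24.7 M⁻¹ times [starting material][free catalyst], while catalyst intermediate B stands at 0.734 times [free catalyst], and I leave idle complex out of the catalyst balance. For winter's charge this gives a ceiling of 0.00481 M, for summer's 0.0108 M, and for noon's 0.0158 M, so winter's is lower than noon's.

*Does the target reach that ceiling?* Dividing its rate by [starting material] leaves a plain approach to the ceiling on a clock that is the integral of [starting material] over time, and the gap shrinks as the exponential of minus the loss constant times that clock. In winter the approach takes about 2.27 s, which is shorter than the run, so I put winter at its ceiling. At noon [starting material] decays at 0.0348 s⁻¹, which makes the clock 0.259 M·s and the closed form gives 0.00687 M. For summer's charge the decay constant is 0.0238 s⁻¹, and the same closed form gives 0.0102 M.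

*But you held partner at its charge, and both catalyst rounds use it?* Yes, so I offer these as upper figures, with noon under 6.87 mM and winter under 4.81 mM. Since summer's figure stands above both, I commit to a row that rises, then falls.

The forecast gives 0.0059 M, 0.0084 M, 0.0095 M, 0.0075 M and 0.0039 M, a row that rises, then falls, holding that at high charge “target sits near its quasi-steady value”.

The flask gives 0.00616 M, 0.00888 M, 0.00976 M, 0.00750 M and 0.00381 M, and the row rises, then falls.

In winter at 40.0 s, with partner at 44.4% of its charge, the weight times the standing concentrations gives 0.00368 M against 0.00381 M of free target, so making and loss run level there. In autumn the same ratio gives 0.00750 M against 0.00750 M, whereas at noon it gives 0.0139 M, above the 0.00616 M that stands in that flask.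

Its constants were drawn at random within sensible limits, and the outcome is calculated.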